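**Retrosynthetic overview**
1. Target 28 ⇐ 7α-hydroxy lactone 27 ⇐ diol 25 (oxidative lactonisation C15→O16, then C7 oxidation). Ring order: temporary C12→O8 γ-lactone on the sclareolide decalin, then the spiro tetrahydrofuran (O9–C13), then the butanolide.
2. Spiro ether 24 ⇐ 5-exo opening of the C13/C16 epoxide 23 by 9α-OH, with inversion at C13.
3. Key C12–C13 bond: intermolecular aldol of the lithium enolate of the (R)-malic acid-derived dioxolanone 15 (fixes C13) with the C12 lactol 11 (masked aldehyde), then deoxygenation at C12.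
4. Ring B oxygens: enone 3 → 8α,9α-epoxide (sets C9–O) → Wharton transposition → 7α,8α-epoxide opened at C8 by the C12 carboxyl (inverts C8 to 8β-O).
5. Rings A and B with C5 and C10 come from (+)-sclareolide.

Assumption: labdane numbering is used throughout (C17 = methyl on C8, C18/C19 = methyls on C4, C20 = methyl on C10, C11–C16 = side chain; "tetranorlabdane" = 13,14,15,16-tetranorlabdane), α/β refer to the usual decalin drawing with the C10 methyl β, and (R)-malic acid is taken as an inexpensive commercial material.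

**Step 1**
Reactants: 1 (+)-sclareolide
Product: 2 methyl 13,14,15,16-tetranorlabd-8-en-12-oate
Conditions: MeOH, conc. H2SO4 (cat.), reflux, 24 h
Reagents that add atoms: methanol, CO
Why: Acid-catalysed lactone methanolysis and E1 dehydration under equilibrating conditions should funnel the tertiary C8 cation to the tetrasubstituted 8(9)-alkene (minor 7-ene and 8(17)-ene isomers are removed on AgNO3-silica), while C5 and C10 are untouched chiral-pool centres.

**Step 2**
Reactants: 2 methyl 13,14,15,16-tetranorlabd-8-en-12-oate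
Product: 3 methyl 7-oxo-13,14,15,16-tetranorlabd-8-en-12-oate
Conditions: CrO3 (15 equiv), 3,5-dimethylpyrazole (15 equiv), CH2Cl2, −20 °C, 4 h
Reagents that add atoms: chromium trioxide, O=[Cr](=O)=O
Why: Chromium-mediated allylic oxidation (CrO3–3,5-dimethylpyrazole) converts the accessible ring allylic methylene C7 of the tetrasubstituted alkene into the conjugated enone, and no stereocentre is formed.

**Step 3**
Reactants: 3 methyl 7-oxo-13,14,15,16-tetranorlabd-8-en-12-oate
Product: 5 8α,9α-epoxy-7-oxo-13,14,15,16-tetranorlabdan-12-oic acid, via enone acid 4 (not isolated)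
Conditions: LiOH·H2O (3 equiv), THF–H2O, rt; then 30% aq. H2O2 (5 equiv), 0 °C → rt; then 1 M HCl to pH 3
Reagents that add atoms: lithium hydroxide, [Li+].[OH-]; hydrogen peroxide, OO
Why: Saponification followed by Weitz–Scheffer nucleophilic epoxidation, in which hydroperoxide adds axially to C9 on the α face anti to the angular C10 methyl so that the 8α,9α-epoxide (and hence the α C9–O bond of the target) is set, the carboxylate form preventing E1cB opening of the epoxide.

**Step 4**
Reactants: 5 8α,9α-epoxy-7-oxo-13,14,15,16-tetranorlabdan-12-oic acid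
Product: 7 9α-hydroxy-13,14,15,16-tetranorlabd-7-en-12-oic acid, via epoxy hydrazone 6 (not isolated)
Conditions: N2H4·H2O (3 equiv), AcOH (0.2 equiv), MeOH, 0 °C → rt
Reagents that add atoms: none
Why: Wharton transposition, in which the epoxy hydrazone fragments with loss of N2 to the tertiary allylic alcohol with the double bond at C7=C8, the C9–O bond never being broken so that the 9α configuration is retained.

**Step 5**
Reactants: 7 9α-hydroxy-13,14,15,16-tetranorlabd-7-en-12-oic acid
Product: 9 7α,9α-dihydroxy-13,14,15,16-tetranorlabdan-12,8β-olide, via epoxy hydroxy acid 8 (not isolated)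
Conditions: mCPBA (1.2 equiv), CH2Cl2, 0 °C → rt
Reagents that add atoms: mCPBA (3-chloroperoxybenzoic acid), OOC(=O)c1cccc(Cl)c1
Why: Hydroxyl-directed (Henbest) epoxidation on the less hindered α face gives the 7α,8α-epoxide, which the β-oriented carboxylic acid opens at tertiary C8 in a 5-exo, trans-diaxial (Fürst–Plattner) lactonisation with inversion, setting the 8β-O/8α-CH3 centre and leaving a 7α-hydroxyl.

**Step 6**
Reactants: 9 7α,9α-dihydroxy-13,14,15,16-tetranorlabdan-12,8β-olide
Product: 10 7α,9α-O-benzylidene-8β-oxy-13,14,15,16-tetranorlabdan-12,8β-olide (phenyl exo)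
Conditions: PhCH(OMe)2 (1.5 equiv), CSA (5 mol %), CH2Cl2, rt
Reagents that add atoms: benzaldehyde dimethyl acetal, COC(OC)c1ccccc1
Why: Acid-catalysed transacetalisation bridges the cis-1,3-diaxial 7α,9α-diol as a six-membered benzylidene acetal, the acetal centre settling under thermodynamic control with phenyl exo and its hydrogen facing ring B.

**Step 7**
Reactants: 10 benzylidene-protected lactone
Product: 11 7α,9α-O-benzylidene-8β,12-epoxy-13,14,15,16-tetranorlabdan-12-ol (lactol; C12 anomers)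
Conditions: i-Bu2AlH (1.2 equiv), CH2Cl2, −78 °C; aq. potassium sodium tartrate
Reagents that add atoms: none
Why: Partial reduction of the γ-lactone by i-Bu2AlH stops at the stable tetrahedral aluminate at −78 °C and delivers the lactol, a masked C12 aldehyde, without touching the acetal.

**Step 8**
Reactants: 12 (R)-malic acid
Product: 13 2-[(2R,4R)-2-tert-butyl-5-oxo-1,3-dioxolan-4-yl]acetic acid
Conditions: t-BuCHO (1.5 equiv), TsOH·H2O (cat.), H2SO4 (cat.), pentane, reflux, Dean–Stark; recrystallisation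
Reagents that add atoms: pivalaldehyde, CC(C)(C)C=O
Why: Seebach acetalisation of the α-hydroxy acid unit gives the cis-2,5-disubstituted dioxolanone under thermodynamic control, so the new acetal centre (2R) is dictated by the malic acid stereocentre.

**Step 9**
Reactants: 13 2-[(2R,4R)-2-tert-butyl-5-oxo-1,3-dioxolan-4-yl]acetic acid
Product: 14 (2R,5R)-2-tert-butyl-5-(2-hydroxyethyl)-1,3-dioxolan-4-one
Conditions: BH3·SMe2 (1.2 equiv), THF, 0 °C → rt; MeOH quench
Reagents that add atoms: none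
Why: Chemoselective borane reduction, in which the free carboxylic acid (via its acyloxyborane) is reduced much faster than the dioxolanone carbonyl and neither stereocentre is touched.

**Step 10**
Reactants: 14 (2R,5R)-2-tert-butyl-5-(2-hydroxyethyl)-1,3-dioxolan-4-one
Product: 15 (2R,5R)-2-tert-butyl-5-[2-(tert-butyldiphenylsilyloxy)ethyl]-1,3-dioxolan-4-one
Conditions: TBDPSCl (1.1 equiv), imidazole (2.2 equiv), CH2Cl2, 0 °C → rt
Reagents that add atoms: TBDPSCl (tert-butylchlorodiphenylsilane), CC(C)(C)[Si](Cl)(c1ccccc1)c1ccccc1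
Why: Silylation of the primary alcohol under mild imidazole catalysis blocks translactonisation and masks C15 at the alcohol oxidation level.

**Step 11**
Reactants: 11 lactol (C12 aldehyde equivalent); 15 silyl-protected dioxolanone
Product: 17 (2R,5S)-5-[7α,9α-O-benzylidene-8β,12-dihydroxy-13,14,15,16-tetranorlabdan-12-yl]-2-tert-butyl-5-[2-(tert-butyldiphenylsilyloxy)ethyl]-1,3-dioxolan-4-one (C12 epimers), via lithium enolate 16 (not isolated)
Conditions: 15 (3.5 equiv), LiN(i-Pr)2 (3.5 equiv), THF, −78 °C, 45 min; then 11, −78 → −45 °C, 3 h; AcOH quench at −78 °C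
Reagents that add atoms: none
Why: Intermolecular aldol addition in which the aldehyde (released from the lithium lactolate by ring–chain equilibration) attacks the planar enolate on the face anti to the tert-butyl group, so C12 replaces the original hydrogen with retention (Seebach self-regeneration of stereocentres) and fixes the quaternary C13, the C12 carbinol forming as an inconsequential mixture.

**Step 12**
Reactants: 17 aldol adduct
Product: 18 12-O-(phenoxythiocarbonyl) derivative of 17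
Conditions: PhOC(S)Cl (1.5 equiv), pyridine (3 equiv), DMAP (0.2 equiv), CH2Cl2, 0 °C → rt
Reagents that add atoms: O-phenyl chlorothionoformate, S=C(Cl)Oc1ccccc1
Why: DMAP-catalysed acylation converts the only secondary hydroxyl into the thionocarbonate needed for Barton–McCombie deoxygenation, the tertiary 8β-OH being too hindered to react and the non-basic conditions avoiding retro-aldol cleavage.

**Step 13**
Reactants: 18 thionocarbonate
Product: 19 (2R,5R)-5-[2-(7α,9α-O-benzylidene-8β-hydroxy-13,14,15,16-tetranorlabdan-11-yl)ethyl-type side chain: 7α,9α-O-benzylidene-8β-hydroxy-13,14,15,16-tetranorlabdan-12-yl]-2-tert-butyl-5-[2-(tert-butyldiphenylsilyloxy)ethyl]-1,3-dioxolan-4-one (C12 now CH2)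
Conditions: Bu3SnH (2 equiv), AIBN (0.2 equiv), toluene, 90 °C
Reagents that add atoms: none
Why: Barton–McCombie radical deoxygenation, in which the stannyl radical adds to C=S, the C12–O bond fragments and the secondary radical is quenched by Bu3SnH, erasing the C12 stereocentre without touching C13.

**Step 14**
Reactants: 19 deoxygenated dioxolanone
Product: 20 (13R)-7α,9α-O-benzylidene-15-(tert-butyldiphenylsilyloxy)labdane-8β,13,16-triol
Conditions: LiAlH4 (2.5 equiv), THF, 0 °C; Na2SO4·10H2O quench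
Reagents that add atoms: none
Why: Hydride reduction of the dioxolanone carbonyl (C16) to CH2OH releases the acetal as neopentyl alcohol and unveils the tertiary C13 alcohol with retention, since no bond to C13 is broken.

**Step 15**
Reactants: 20 benzylidene-protected triol
Product: 21 (13R)-15-(tert-butyldiphenylsilyloxy)labdane-7α,8β,9α,13,16-pentaol
Conditions: H2 (1 atm), Pd(OH)2/C, EtOAc–EtOH, rt
Reagents that add atoms: none
Why: Neutral hydrogenolysis of the benzylidene acetal frees the 7α- and 9α-hydroxyls without affecting the silyl ether or any stereocentre.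

**Step 16**
Reactants: 21 pentaol
Product: 23 (13R)-13,16-epoxy-15-(tert-butyldiphenylsilyloxy)labdane-7α,8β,9α-triol, via primary tosylate 22 (not isolated)
Conditions: TsCl (1.1 equiv), Et3N (1.5 equiv), Bu2SnO (5 mol %), CH2Cl2, rt; then K2CO3 (3 equiv), MeOH, 0 °C → rt
Reagents that add atoms: none
Why: Bu2SnO-catalysed sulfonylation selects the primary hydroxyl of the 1,2-diol through its stannylene acetal, and base then closes the epoxide by intramolecular Williamson displacement at C16, keeping the C13–O bond and configuration.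

**Step 17**
Reactants: 23 hydroxy epoxide
Product: 24 (13S)-9α,13-epoxy-15-(tert-butyldiphenylsilyloxy)labdane-7α,8β,16-triol
Conditions: CSA (10 mol %), CH2Cl2, 0 °C → rt
Reagents that add atoms: none
Why: Acid-catalysed 5-exo-tet epoxide opening, in which the 9α-hydroxyl attacks the tertiary epoxide carbon anti to the leaving oxygen so that C13 is inverted to the required 13S spiro ether while the α C9–O bond is unchanged and the former malate oxygen ends on C16.

**Step 18**
Reactants: 24 silyl-protected spiro ether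
Product: 25 (13S)-9α,13-epoxylabdane-7α,8β,15,16-tetraol
Conditions: Bu4NF (1.5 equiv), THF, rt
Reagents that add atoms: none
Why: Fluoride-mediated desilylation frees the primary C15 alcohol under conditions that leave the spiro ether and all stereocentres intact.

**Step 19**
Reactants: 25 tetraol
Product: 27 (13S)-9α,13-epoxy-7α,8β-dihydroxylabdan-15,16-olide, via lactol 26 (not isolated)
Conditions: TEMPO (20 mol %), PhI(OAc)2 (2.5 equiv), CH2Cl2, rt
Reagents that add atoms: none
Why: TEMPO-mediated oxidative lactonisation, in which the unhindered primary C15 alcohol is oxidised in preference to the neopentylic C16–OH and the axial 7α-OH, the aldehyde closes to the lactol with C16–OH and is oxidised again to the γ-lactone.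

**Step 20**
Reactants: 27 7α-hydroxy lactone
Product: 28 (13S)-9α,13-epoxy-8β-hydroxy-7-oxolabdan-15,16-olide (target)
Conditions: Dess–Martin periodinane (1.5 equiv), CH2Cl2, rt
Reagents that add atoms: none
Why: Dess–Martin oxidation of the remaining secondary 7α-alcohol gives the C7 ketone, the trans-diaxial tertiary 8β-OH being unable to take part in glycol cleavage and C8 having no hydrogen to epimerise.

**Compound list**
1 | (+)-sclareolide, (3aR,5aS,9aS,9bR)-3a,6,6,9a-tetramethyldecahydronaphtho[2,1-b]furan-2(1H)-one | CC1(C)CCC[C@@]2(C)[C@H]1CC[C@@]1(C)OC(=O)C[C@H]21 | starting material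
2 | methyl 13,14,15,16-tetranorlabd-8-en-12-oate (5S,10S) | CC1(C)CCC[C@@]2(C)[C@H]1CCC(C)=C2CC(=O)OC | intermediate
3 | methyl 7-oxo-13,14,15,16-tetranorlabd-8-en-12-oate | CC1(C)CCC[C@@]2(C)[C@H]1CC(=O)C(C)=C2CC(=O)OC | intermediate
4 | 7-oxo-13,14,15,16-tetranorlabd-8-en-12-oic acid | CC1(C)CCC[C@@]2(C)[C@H]1CC(=O)C(C)=C2CC(=O)O | intermediate (not isolated)
5 | 8α,9α-epoxy-7-oxo-13,14,15,16-tetranorlabdan-12-oic acid | CC1(C)CCC[C@@]2(C)[C@H]1CC(=O)[C@@]3(C)O[C@@]23CC(=O)O | intermediate
6 | 7-hydrazone of 5 | CC1(C)CCC[C@@]2(C)[C@H]1CC(=NN)[C@@]3(C)O[C@@]23CC(=O)O | intermediate (not isolated)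
7 | 9α-hydroxy-13,14,15,16-tetranorlabd-7-en-12-oic acid | CC1(C)CCC[C@@]2(C)[C@H]1CC=C(C)[C@]2(O)CC(=O)O | intermediate
8 | 7α,8α-epoxy-9α-hydroxy-13,14,15,16-tetranorlabdan-12-oic acid | CC1(C)CCC[C@@]2(C)[C@H]1C[C@H]3O[C@@]3(C)[C@]2(O)CC(=O)O | intermediate (not isolated)
9 | 7α,9α-dihydroxy-13,14,15,16-tetranorlabdan-12,8β-olide (8α-methyl, cis-fused γ-lactone) | CC1(C)CCC[C@@]2(C)[C@H]1C[C@@H](O)[C@]1(C)OC(=O)C[C@]21O | intermediate
10 | 7α,9α-O-benzylidene acetal of 9 (phenyl exo, acetal hydrogen facing ring B) | CC1(C)CCC[C@@]2(C)[C@H]1C[C@H]1O[C@H](c3ccccc3)O[C@@]23CC(=O)O[C@@]13C | intermediate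
11 | 7α,9α-O-benzylidene-8β,12-epoxy-13,14,15,16-tetranorlabdan-12-ol (lactol, C12 anomers) | CC1(C)CCC[C@@]2(C)[C@H]1C[C@H]1O[C@H](c3ccccc3)O[C@@]23CC(O)O[C@@]13C | intermediate
12 | (R)-malic acid, (2R)-2-hydroxybutanedioic acid | OC(=O)C[C@@H](O)C(=O)O | starting material
13 | 2-[(2R,4R)-2-tert-butyl-5-oxo-1,3-dioxolan-4-yl]acetic acid | CC(C)(C)[C@@H]1O[C@H](CC(=O)O)C(=O)O1 | intermediate
14 | (2R,5R)-2-tert-butyl-5-(2-hydroxyethyl)-1,3-dioxolan-4-one | CC(C)(C)[C@@H]1O[C@H](CCO)C(=O)O1 | intermediate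
15 | (2R,5R)-2-tert-butyl-5-[2-(tert-butyldiphenylsilyloxy)ethyl]-1,3-dioxolan-4-one | CC(C)(C)[C@@H]1O[C@H](CCO[Si](c2ccccc2)(c2ccccc2)C(C)(C)C)C(=O)O1 | intermediate
16 | lithium enolate of 15 | CC(C)(C)[C@@H]1OC(CCO[Si](c2ccccc2)(c2ccccc2)C(C)(C)C)=C([O-])O1.[Li+] | intermediate (not isolated)
17 | aldol adduct, (2R,5S)-dioxolanone carrying at C5 the 7α,9α-O-benzylidene-8β,12-dihydroxy-tetranorlabdan-12-yl group (C12 epimers) and the 2-(TBDPS-oxy)ethyl group | CC1(C)CCC[C@@]2(C)[C@H]1C[C@H]1O[C@H](c3ccccc3)O[C@]2(CC(O)[C@]4(CCO[Si](c5ccccc5)(c5ccccc5)C(C)(C)C)O[C@@H](C(C)(C)C)OC4=O)[C@@]1(C)O | intermediate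
18 | 12-O-(phenoxythiocarbonyl) derivative of 17 | CC1(C)CCC[C@@]2(C)[C@H]1C[C@H]1O[C@H](c3ccccc3)O[C@]2(CC(OC(=S)Oc3ccccc3)[C@]4(CCO[Si](c5ccccc5)(c5ccccc5)C(C)(C)C)O[C@@H](C(C)(C)C)OC4=O)[C@@]1(C)O | intermediate
19 | 12-deoxy compound, (2R,5R)-dioxolanone (C13 = dioxolanone C5, 13R) | CC1(C)CCC[C@@]2(C)[C@H]1C[C@H]1O[C@H](c3ccccc3)O[C@]2(CC[C@]4(CCO[Si](c5ccccc5)(c5ccccc5)C(C)(C)C)O[C@@H](C(C)(C)C)OC4=O)[C@@]1(C)O | intermediate
20 | (13R)-7α,9α-O-benzylidene-15-(tert-butyldiphenylsilyloxy)labdane-8β,13,16-triol | CC1(C)CCC[C@@]2(C)[C@H]1C[C@H]1O[C@H](c3ccccc3)O[C@]2(CC[C@](O)(CO)CCO[Si](c4ccccc4)(c4ccccc4)C(C)(C)C)[C@@]1(C)O | intermediate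
21 | (13R)-15-(tert-butyldiphenylsilyloxy)labdane-7α,8β,9α,13,16-pentaol | CC1(C)CCC[C@@]2(C)[C@H]1C[C@@H](O)[C@](C)(O)[C@]2(O)CC[C@](O)(CO)CCO[Si](c3ccccc3)(c3ccccc3)C(C)(C)C | intermediate
22 | 16-O-tosylate of 21 | CC1(C)CCC[C@@]2(C)[C@H]1C[C@@H](O)[C@](C)(O)[C@]2(O)CC[C@](O)(COS(=O)(=O)c3ccc(C)cc3)CCO[Si](c3ccccc3)(c3ccccc3)C(C)(C)C | intermediate (not isolated)
23 | (13R)-13,16-epoxy-15-(tert-butyldiphenylsilyloxy)labdane-7α,8β,9α-triol | CC1(C)CCC[C@@]2(C)[C@H]1C[C@@H](O)[C@](C)(O)[C@]2(O)CC[C@]3(CO3)CCO[Si](c4ccccc4)(c4ccccc4)C(C)(C)C | intermediate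
24 | (13S)-9α,13-epoxy-15-(tert-butyldiphenylsilyloxy)labdane-7α,8β,16-triol | CC1(C)CCC[C@@]2(C)[C@H]1C[C@@H](O)[C@](C)(O)[C@]21CC[C@@](CO)(CCO[Si](c3ccccc3)(c3ccccc3)C(C)(C)C)O1 | intermediate
25 | (13S)-9α,13-epoxylabdane-7α,8β,15,16-tetraol | CC1(C)CCC[C@@]2(C)[C@H]1C[C@@H](O)[C@](C)(O)[C@]21CC[C@@](CO)(CCO)O1 | intermediate
26 | (13S)-9α,13:15,16-diepoxylabdane-7α,8β,15-triol (lactol, C15 anomers) | CC1(C)CCC[C@@]2(C)[C@H]1C[C@@H](O)[C@](C)(O)[C@]21CC[C@]2(COC(O)C2)O1 | intermediate (not isolated)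
27 | (13S)-9α,13-epoxy-7α,8β-dihydroxylabdan-15,16-olide | CC1(C)CCC[C@@]2(C)[C@H]1C[C@@H](O)[C@](C)(O)[C@]21CC[C@]2(COC(=O)C2)O1 | intermediate
28 | (5S,8R,9S,10S,13S)-9α,13-epoxy-8β-hydroxy-7-oxolabdan-15,16-olide | CC1(C)CCC[C@@]2(C)[C@H]1CC(=O)[C@](C)(O)[C@]21CC[C@]2(COC(=O)C2)O1 | target

**Totals**
Total steps: 20. Longest linear sequence: 17 steps (steps 1–7 and 11–20, from 1 to 28). The side-chain branch (steps 8–10) joins at step 11.

**Three steps most likely to fail, with fallbacks**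

Step 2 (allylic oxidation; it also carries the isomer-purity risk of step 1). C11 is both allylic and α to the ester, so oxidation there or over-oxidation can compete with C7. The fallback sets out from 2 and comes back at 5. LiAlH4 reduces 2 to 13,14,15,16-tetranorlabd-8-en-12-ol F1, and Ac2O/pyridine gives 13,14,15,16-tetranorlabd-8-en-12-yl acetate F2, in which C11 is no longer activated by a carbonyl. CrO3/3,5-dimethylpyrazole then oxidises the ring methylene to 7-oxo-13,14,15,16-tetranorlabd-8-en-12-yl acetate F3. Alkaline H2O2 (NaOH, MeOH) epoxidises the enone from the α face and cleaves the acetate to 8α,9α-epoxy-12-hydroxy-13,14,15,16-tetranorlabdan-7-one F4. TEMPO/PhI(OAc)2 in MeCN–H2O oxidises the primary alcohol to acid 5.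

Step 11 (aldol on the lactol). The lithium lactolate may open too slowly at temperatures where the enolate and the aldolate are stable. The fallback sets out from 10 (with enolate 16 made from 15 as before) and comes back at 17. The C12–C13 bond is made instead by a Claisen-type acylation: lactone 10 is added to enolate 16 at −78 °C, again anti to the tert-butyl group, giving after quench the 12-oxo analogue of 17 F5 (in equilibrium with its 8β,12-hemiketal). NaBH4/CeCl3·7H2O in MeOH at −40 °C reduces the C12 ketone to 17.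

Step 17 (epoxide cyclisation). The tertiary 8β-OH could compete in a 6-exo opening, or the 2,2-disubstituted epoxide could rearrange to an aldehyde. The fallback sets out from 20 and comes back at 27; it trades the stereospecific opening for a reversible conjugate addition, so the C13 epimers must be separated. Bu4NF gives (13R)-7α,9α-O-benzylidenelabdane-8β,13,15,16-tetraol F6, and TEMPO/PhI(OAc)2 gives (13R)-7α,9α-O-benzylidene-8β,13-dihydroxylabdan-15,16-olide F7. Ac2O/DMAP gives the 13-O-acetate of F7 F8, and DBU eliminates acetic acid (E1cB) to 7α,9α-O-benzylidene-8β-hydroxylabd-13-en-15,16-olide F9. 80% aq. AcOH at 40 °C removes the acetal to give 7α,8β,9α-trihydroxylabd-13-en-15,16-olide F10. Catalytic DBU in CH2Cl2 then effects intramolecular oxa-Michael addition of 9α-OH to C13, giving 27 together with (13R)-9α,13-epoxy-7α,8β-dihydroxylabdan-15,16-olide F11, which is separated by chromatography and re-equilibrated under the same base.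

**Further compounds**
F1 | step 2 | 13,14,15,16-tetranorlabd-8-en-12-ol | CC1(C)CCC[C@@]2(C)[C@H]1CCC(C)=C2CCO
F2 | step 2 | 13,14,15,16-tetranorlabd-8-en-12-yl acetate | CC1(C)CCC[C@@]2(C)[C@H]1CCC(C)=C2CCOC(C)=O
F3 | step 2 | 7-oxo-13,14,15,16-tetranorlabd-8-en-12-yl acetate | CC1(C)CCC[C@@]2(C)[C@H]1CC(=O)C(C)=C2CCOC(C)=O
F4 | step 2 | 8α,9α-epoxy-12-hydroxy-13,14,15,16-tetranorlabdan-7-one | CC1(C)CCC[C@@]2(C)[C@H]1CC(=O)[C@@]3(C)O[C@@]23CCO
F5 | step 11 | 12-oxo analogue of 17, (2R,5S)-dioxolanone | CC1(C)CCC[C@@]2(C)[C@H]1C[C@H]1O[C@H](c3ccccc3)O[C@]2(CC(=O)[C@]4(CCO[Si](c5ccccc5)(c5ccccc5)C(C)(C)C)O[C@@H](C(C)(C)C)OC4=O)[C@@]1(C)O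
F6 | step 17 | (13R)-7α,9α-O-benzylidenelabdane-8β,13,15,16-tetraol | CC1(C)CCC[C@@]2(C)[C@H]1C[C@H]1O[C@H](c3ccccc3)O[C@]2(CC[C@](O)(CO)CCO)[C@@]1(C)O
F7 | step 17 | (13R)-7α,9α-O-benzylidene-8β,13-dihydroxylabdan-15,16-olide | CC1(C)CCC[C@@]2(C)[C@H]1C[C@H]1O[C@H](c3ccccc3)O[C@]2(CC[C@]4(O)COC(=O)C4)[C@@]1(C)O
F8 | step 17 | 13-O-acetate of F7 | CC1(C)CCC[C@@]2(C)[C@H]1C[C@H]1O[C@H](c3ccccc3)O[C@]2(CC[C@]4(OC(C)=O)COC(=O)C4)[C@@]1(C)O
F9 | step 17 | 7α,9α-O-benzylidene-8β-hydroxylabd-13-en-15,16-olide | CC1(C)CCC[C@@]2(C)[C@H]1C[C@H]1O[C@H](c3ccccc3)O[C@]2(CCC4=CC(=O)OC4)[C@@]1(C)O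
F10 | step 17 | 7α,8β,9α-trihydroxylabd-13-en-15,16-olide | CC1(C)CCC[C@@]2(C)[C@H]1C[C@@H](O)[C@](C)(O)[C@]2(O)CCC1=CC(=O)OC1
F11 | step 17 | (13R)-9α,13-epoxy-7α,8β-dihydroxylabdan-15,16-olide (13-epimer of 27) | CC1(C)CCC[C@@]2(C)[C@H]1C[C@@H](O)[C@](C)(O)[C@]21CC[C@@]2(COC(=O)C2)O1
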